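## Analysis of the target

The target is a germacranolide: a ten-membered carbocycle (C1–C10) carrying a trans-fused α-methylene-γ-lactone across C6–C7 (C12 carbonyl, O on C6), a C4–C5 epoxide, a 1(10)E,2Z-dienoate with the C14 methyl ester on C10, an acetate on C9 and a (2S,3S)-2,3-dimethyloxirane-2-carboxylate on C8. Six contiguous ring stereocenters (4R,5R,6S,7R,8S,9S) are present. The epoxide is trans (C3 and C6 on opposite faces), O5/O6 are threo, H6/H7 are trans, the C7 branch is anti to O8, and O8/O9 are threo. The sensitive groups are the exo-methylene lactone (Michael acceptor), the C9 acetate (allylic, next to an enoate, open to SN2′ loss), the vinyl epoxide, two vicinal esters that can migrate, and a cis,cis-diene that can isomerize. The difficulty is the medium ring with its two ring-cis alkenes together with dense, differentiated oxygenation on five adjacent carbons. The feature used here is C10: it sits between the C14 ester carbon and the oxygenated C9 and is doubly bonded to C1, so with C9 as a ketone C10 is the methylene of a β-keto ester and C1 is an aldehyde carbon. The C10=C1 bond can therefore be made by condensation, and that condensation can close the ring.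

## Retrosynthetic reasoning

Lactone last. The lactone C12–O6 bond of 37 is cut to the 2-methylene-1,4-diol 34. The exo-methylene lactone is the most electrophilic group of the target, whereas the diol oxidation level is inert to amines and hydride. Forward, chemoselective oxidation of the primary allylic alcohol must give the lactol and then the lactone. Diol 34 comes from bis-silyl ether 33.

Esters. The C8–O acyl bond of 33 is cut to alcohol 27 and epoxy acid 31, so the fragile epoxy ester arrives intact and late. 27 comes from 26 (selective loss of the C8 triethylsilyl group) and 26 from alcohol 25 (acetylation). O8 and O9 are differentiated by origin: O9 is formed free in the reduction while O8 is still silylated. Acid 31 is cut to angelic acid 28 through alcohols 29 and 30; a Sharpless epoxidation sets both of its stereocenters.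

C9–H. Alcohol 25 is traced to ketone 24. The ketone is needed for the ring closure; forward, a 1,2-selective reduction must deliver hydride anti to the C8–O bond.

C10=C1, the ring-closing cut. Ketone 24 is opened at C10=C1 to the acyclic keto ester enal 23. This is the only ring bond whose formation creates no stereocenter and needs no metal, and it puts the geometry of the new alkene under the control of the ring. Cutting C6–C7, C7–C8 or C8–C9 instead would form stereocenters during cyclization, and cutting C2=C3 would need a Z-selective macro-olefination. Everything stereochemical is then settled on an open chain by reagent control.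

Enal and keto ester. Enal 23 comes from Z-allylic alcohol 22 and that from propargylic alcohol 21, so the alkyne masks the cis alkene until two steps before ring closure. The C9 ketone of 21 is traced to ynoate 19 (hydration through enamine 20), and 19 to 18 and 17. The C8–C9 bond of 17 is cut to aldehyde 15 and methyl propiolate 16; this brings in C9, C10 and C14 together and sets C8 under catalyst control.

C6–C7. Aldehyde 15 is traced through 14 and 13 to allylic alcohol 12, whose C12 oxygen comes from allylic oxidation of isopropenyl compound 11. The C6–C7 bond of the parent aldol 10 is cut to epoxy aldehyde 6 and enoyl imide 9 (from 7 and 8). A syn-aldol sets C6 and C7 in the sense of the trans-lactone and has to override the aldehyde's own facial bias.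

C1–C6 piece. Aldehyde 6 is traced through 5, 4 and 3 to epoxy alcohol 2 (C1 added to the alkyne as formaldehyde), and 2 to commercial enynol 1 by Sharpless epoxidation, which sets C4 and C5.

## Alternatives that were turned down

Alternative 1: the lactone C6–O bond is cut. A costunolide-synthase-type P450 would hydroxylate the allylic C6–H of seco acid A2 on the α face; spontaneous lactonization would give A1, and the 4,5-alkene would be epoxidized last.
- For: one oxidation sets C6 and closes the lactone without protecting groups. On end-game economy this is stronger than the chosen route, which spends five steps on the same result (C6 silylation, C12 oxidation, silylation, desilylation, oxidative lactonization).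
- Against: the step forms no C–C bond and no part of the carbocycle, so the ten-membered 1(10)E,2Z,4E-triene A2, with both esters in place, must be made first, and that is the hard problem. The natural substrates of these enzymes carry no oxygen at C8 or C9 and no ester at C10, so the enzyme would have to be evolved. C6 must also be distinguished from the other allylic positions, and a late face-selective epoxidation remains.
- Comparison: the chosen strategy offers a ring construction with C4–C8 already fixed by reagent control.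

Alternative 2: C4–C5 and C8–C9 are cut, with a one-carbon ketone bridge between C4 and C9. Heating tropone A4 with bis(silyloxy)diene A5 would give the exo (6+4) adduct A3.
- For: two C–C bonds, the ten-membered ring and four stereocenters in one convergent step, with the ring-cis diene fixed by the tropone. Because the ring is made by cycloaddition, without high dilution, this is more certain in ring formation than the condensation chosen here.
- Against: regiochemistry with two unsymmetrical partners, competition from (4+2) addition, and formation of a quaternary C4 next to the carbonyl. After the cycloaddition the bridging carbonyl must be excised with both of its C–C bonds turned into C–O bonds. C6 then still lacks oxygen, C7 is still an alkene carbon carrying CH2CO2Me instead of the methylene lactone, and O5 must be inverted to form a trans epoxide.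
- Comparison: more than a dozen redox and cleavage steps would follow the key step, against six here, where the oxidation pattern is in place before the ring closes.

Alternative 3: the C5–C10 σ bond is cut. Irradiation of cis-fused hexalin A7 at 254 nm at low temperature would open it conrotatorily to the ten-membered triene A6.
- For: the decalin is easy to build with six-membered-ring stereocontrol, the strain is paid by light, and diene-to-triene photolysis has delivered germacrane rings before. Precedent for the ring-forming step is therefore stronger than for the chosen step.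
- Against: the conjugated triene ester A6 absorbs more strongly than A7, so re-closure, E/Z isomerization and hydrogen shifts compete. Only one of the two conrotatory senses gives 1(10)-cis/4-trans. The exo-methylene lactone is itself photolabile, a quaternary ester-bearing C10 must be built at the ring fusion, and the epoxide and the C8 ester must still be installed afterwards.
- Comparison: the chosen strategy carries the epoxide from the first step as a stereochemical and conformational element and keeps light-sensitive chromophores out of the ring-forming step.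

Key step: step 19

## Route

Remarks on the chemistry:
- Germacrane numbering (C1–C15) is used for atoms.
- Metal salts of numbered compounds (acetylides, enolates, alkoxides) and other transient species of a single operation are treated as forms of the parent compound and are not numbered.
- Compounds 1, 7, 8, 16 and 28 are taken as commercial.
- In step 13 only the face requirement (Re-face addition at C8) is essential; the ProPhenol antipode written is the one assumed to meet it, and its mirror image would be used otherwise.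

Step 1
Reactants: 1 (E)-3-methylpent-2-en-4-yn-1-ol
Product: 2 [(2R,3R)-3-ethynyl-3-methyloxiran-2-yl]methanol
Conditions: Ti(OiPr)4 (10 mol%), D-(−)-diethyl tartrate (12 mol%), t-BuOOH, 4 Å MS, CH2Cl2, −20 °C
Reagents that add atoms: tert-butyl hydroperoxide, CC(C)(C)OO
Why: Sharpless asymmetric epoxidation of an E-trisubstituted allylic alcohol; D-(−)-tartrate directs oxygen to the face that gives the (2R,3R)-epoxide, which sets C4 and C5 (methyl cis to C6, alkyne trans), and the alkyne is inert.

Step 2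
Reactants: 2 [(2R,3R)-3-ethynyl-3-methyloxiran-2-yl]methanol
Product: 3 triethyl{[(2R,3R)-3-ethynyl-3-methyloxiran-2-yl]methoxy}silane
Conditions: Et3SiCl, imidazole, CH2Cl2, 0 °C
Reagents that add atoms: chlorotriethylsilane, CC[Si](Cl)(CC)CC
Why: Routine silylation; it masks the only acidic O–H before the acetylide is made and can later be oxidized off directly.

Step 3
Reactants: 3 triethyl{[(2R,3R)-3-ethynyl-3-methyloxiran-2-yl]methoxy}silane
Product: 4 3-[(2R,3R)-2-methyl-3-(triethylsilyloxymethyl)oxiran-2-yl]prop-2-yn-1-ol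
Conditions: n-BuLi, THF, −78 °C; (CH2O)n, −78 → 0 °C
Reagents that add atoms: formaldehyde (as paraformaldehyde), C=O
Why: Hydroxymethylation of a lithium acetylide adds C1; the acetylide is held at low temperature so that the propargylic epoxide is not opened.

Step 4
Reactants: 4 3-[(2R,3R)-2-methyl-3-(triethylsilyloxymethyl)oxiran-2-yl]prop-2-yn-1-ol
Product: 5 triethyl({(2R,3R)-3-[3-(4-methoxybenzyloxy)prop-1-ynyl]-3-methyloxiran-2-yl}methoxy)silane
Conditions: NaH, 4-methoxybenzyl chloride, Bu4NI (cat.), THF/DMF, 0 °C → rt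
Reagents that add atoms: 4-methoxybenzyl chloride, COc1ccc(CCl)cc1
Why: Williamson etherification; the 4-methoxybenzyl ether is the one group of the route removed oxidatively, so C1–OH can be freed later beside three silyl ethers.

Step 5
Reactants: 5 triethyl({(2R,3R)-3-[3-(4-methoxybenzyloxy)prop-1-ynyl]-3-methyloxiran-2-yl}methoxy)silane
Product: 6 (2S,3R)-3-[3-(4-methoxybenzyloxy)prop-1-ynyl]-3-methyloxirane-2-carbaldehyde
Conditions: (COCl)2, DMSO, CH2Cl2, −78 → −40 °C; Et3N, −78 → 0 °C
Reagents that add atoms: none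
Why: Swern oxidation applied directly to a primary triethylsilyl ether (the chlorosulfonium salt exchanges silicon for sulfur at oxygen and the alkoxysulfonium ylide collapses to the aldehyde), which saves a deprotection; the epoxide carbon C5 is not enolized at this temperature.

Step 6
Reactants: 7 (4S)-4-benzyl-1,3-oxazolidin-2-one; 8 3-methylbut-2-enoyl chloride
Product: 9 (4S)-4-benzyl-3-(3-methylbut-2-enoyl)-1,3-oxazolidin-2-one
Conditions: n-BuLi, THF, −78 °C; then 8, −78 → 0 °C
Reagents that add atoms: none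
Why: N-acylation of the lithiated oxazolidinone gives the aldol donor that carries C7, C8, C11, C12 and C13.

Step 7
Reactants: 9 (4S)-4-benzyl-3-(3-methylbut-2-enoyl)-1,3-oxazolidin-2-one; 6 (2S,3R)-3-[3-(4-methoxybenzyloxy)prop-1-ynyl]-3-methyloxirane-2-carbaldehyde
Product: 10 (4S)-4-benzyl-3-[(2S,3S)-3-hydroxy-3-{(2R,3R)-3-[3-(4-methoxybenzyloxy)prop-1-ynyl]-3-methyloxiran-2-yl}-2-(prop-1-en-2-yl)propanoyl]-1,3-oxazolidin-2-one
Conditions: Bu2BOTf, Et3N, CH2Cl2, −78 → 0 °C; 6, −78 → −20 °C; pH 7 buffer, MeOH, H2O2, 0 °C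
Reagents that add atoms: none
Why: Evans syn-aldol in its deconjugative form: γ-deprotonation gives the Z boron dienolate, which reacts at its α-carbon through a Zimmerman–Traxler chair on the face away from the benzyl group; this sets C6 and C7 in the relationship of the trans-lactone under auxiliary control, which overrides the weak Felkin bias of the epoxy aldehyde (the required adduct has O6 syn to the epoxide oxygen).

Step 8
Reactants: 10 (4S)-4-benzyl-3-[(2S,3S)-3-hydroxy-3-{(2R,3R)-3-[3-(4-methoxybenzyloxy)prop-1-ynyl]-3-methyloxiran-2-yl}-2-(prop-1-en-2-yl)propanoyl]-1,3-oxazolidin-2-one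
Product: 11 (4S)-4-benzyl-3-[(2S,3S)-3-(tert-butyldimethylsilyloxy)-3-{(2R,3R)-3-[3-(4-methoxybenzyloxy)prop-1-ynyl]-3-methyloxiran-2-yl}-2-(prop-1-en-2-yl)propanoyl]-1,3-oxazolidin-2-one
Conditions: TBSOTf, 2,6-lutidine, CH2Cl2, −78 → 0 °C
Reagents that add atoms: tert-butyldimethylsilyl trifluoromethanesulfonate, CC(C)(C)[Si](C)(C)OS(=O)(=O)C(F)(F)F
Why: Silylation of the hindered aldol hydroxyl blocks retro-aldol and keeps O6 out of the coming oxidation; the base is too weak to enolize the imide.

Step 9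
Reactants: 11 (4S)-4-benzyl-3-[(2S,3S)-3-(tert-butyldimethylsilyloxy)-3-{(2R,3R)-3-[3-(4-methoxybenzyloxy)prop-1-ynyl]-3-methyloxiran-2-yl}-2-(prop-1-en-2-yl)propanoyl]-1,3-oxazolidin-2-one
Product: 12 (4S)-4-benzyl-3-[(2S,3S)-3-(tert-butyldimethylsilyloxy)-2-(3-hydroxyprop-1-en-2-yl)-3-{(2R,3R)-3-[3-(4-methoxybenzyloxy)prop-1-ynyl]-3-methyloxiran-2-yl}propanoyl]-1,3-oxazolidin-2-one
Conditions: SeO2 (0.5 equiv), t-BuOOH, CH2Cl2, rt
Reagents that add atoms: tert-butyl hydroperoxide (oxygen relayed through SeO2), CC(C)(C)OO; selenium dioxide, O=[Se]=O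
Why: Riley allylic oxidation (ene reaction at the terminal CH2, then [2,3]-shift); of the two allylic positions on the substituted alkene carbon the methyl group reacts in preference to the hindered, carbonyl-deactivated C7 methine, giving the 2-(hydroxymethyl)vinyl group, the masked lactone carbonyl C12.

Step 10
Reactants: 12 (4S)-4-benzyl-3-[(2S,3S)-3-(tert-butyldimethylsilyloxy)-2-(3-hydroxyprop-1-en-2-yl)-3-{(2R,3R)-3-[3-(4-methoxybenzyloxy)prop-1-ynyl]-3-methyloxiran-2-yl}propanoyl]-1,3-oxazolidin-2-one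
Product: 13 (4S)-4-benzyl-3-[(2S,3S)-3-(tert-butyldimethylsilyloxy)-2-[3-(tert-butyldiphenylsilyloxy)prop-1-en-2-yl]-3-{(2R,3R)-3-[3-(4-methoxybenzyloxy)prop-1-ynyl]-3-methyloxiran-2-yl}propanoyl]-1,3-oxazolidin-2-one
Conditions: TBDPSCl, imidazole, DMF, 0 °C → rt
Reagents that add atoms: tert-butyl(chloro)diphenylsilane, CC(C)(C)[Si](Cl)(c1ccccc1)c1ccccc1
Why: Silylation of the primary allylic alcohol; the acid-stable TBDPS group is chosen so that the C8 triethylsilyl ether can later be removed beside it with protic acid.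

Step 11
Reactants: 13 (4S)-4-benzyl-3-[(2S,3S)-3-(tert-butyldimethylsilyloxy)-2-[3-(tert-butyldiphenylsilyloxy)prop-1-en-2-yl]-3-{(2R,3R)-3-[3-(4-methoxybenzyloxy)prop-1-ynyl]-3-methyloxiran-2-yl}propanoyl]-1,3-oxazolidin-2-one
Product: 14 (2R,3S)-3-(tert-butyldimethylsilyloxy)-2-[3-(tert-butyldiphenylsilyloxy)prop-1-en-2-yl]-3-{(2R,3R)-3-[3-(4-methoxybenzyloxy)prop-1-ynyl]-3-methyloxiran-2-yl}propan-1-ol
Conditions: LiBH4, MeOH (1 equiv), Et2O, 0 °C
Reagents that add atoms: none
Why: Reductive cleavage of the N-acyl oxazolidinone to the primary alcohol without epimerizing C7; the epoxide and the ethers are not reduced at 0 °C, and the auxiliary is recovered.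

Step 12
Reactants: 14 (2R,3S)-3-(tert-butyldimethylsilyloxy)-2-[3-(tert-butyldiphenylsilyloxy)prop-1-en-2-yl]-3-{(2R,3R)-3-[3-(4-methoxybenzyloxy)prop-1-ynyl]-3-methyloxiran-2-yl}propan-1-ol
Product: 15 (2S,3S)-3-(tert-butyldimethylsilyloxy)-2-[3-(tert-butyldiphenylsilyloxy)prop-1-en-2-yl]-3-{(2R,3R)-3-[3-(4-methoxybenzyloxy)prop-1-ynyl]-3-methyloxiran-2-yl}propanal
Conditions: Dess–Martin periodinane, pyridine, CH2Cl2, 0 °C
Reagents that add atoms: none
Why: Buffered Dess–Martin oxidation gives the α-branched β,γ-unsaturated aldehyde without epimerization at C7 or migration of the alkene; 15 is used at once.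

Step 13
Reactants: 15 (2S,3S)-3-(tert-butyldimethylsilyloxy)-2-[3-(tert-butyldiphenylsilyloxy)prop-1-en-2-yl]-3-{(2R,3R)-3-[3-(4-methoxybenzyloxy)prop-1-ynyl]-3-methyloxiran-2-yl}propanal; 16 methyl prop-2-ynoate
Product: 17 methyl (4S,5R,6S)-6-(tert-butyldimethylsilyloxy)-5-[3-(tert-butyldiphenylsilyloxy)prop-1-en-2-yl]-4-hydroxy-6-{(2R,3R)-3-[3-(4-methoxybenzyloxy)prop-1-ynyl]-3-methyloxiran-2-yl}hex-2-ynoate
Conditions: 16 (3 equiv), Me2Zn (3 equiv), (R,R)-ProPhenol (20 mol%), Ph3PO (40 mol%), toluene, 4 °C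
Reagents that add atoms: none
Why: Zinc–ProPhenol catalysed alkynylation of an aldehyde with methyl propiolate; the dinuclear zinc complex delivers the alkynyl group under catalyst control, and addition to the Re face of C8 gives the (4S)-carbinol, anti to the C7 branch, while bringing in C9, C10 and C14 in one step.

Step 14
Reactants: 17 methyl (4S,5R,6S)-6-(tert-butyldimethylsilyloxy)-5-[3-(tert-butyldiphenylsilyloxy)prop-1-en-2-yl]-4-hydroxy-6-{(2R,3R)-3-[3-(4-methoxybenzyloxy)prop-1-ynyl]-3-methyloxiran-2-yl}hex-2-ynoate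
Product: 18 methyl (4S,5R,6S)-6-(tert-butyldimethylsilyloxy)-5-[3-(tert-butyldiphenylsilyloxy)prop-1-en-2-yl]-6-{(2R,3R)-3-[3-(4-methoxybenzyloxy)prop-1-ynyl]-3-methyloxiran-2-yl}-4-(triethylsilyloxy)hex-2-ynoate
Conditions: Et3SiOTf, 2,6-lutidine, CH2Cl2, −78 °C
Reagents that add atoms: triethylsilyl trifluoromethanesulfonate, CC[Si](CC)(CC)OS(=O)(=O)C(F)(F)F
Why: Silylation under non-acidic conditions; O8 must be capped before the keto ester is unveiled (a free γ-hydroxy keto ester would close to a tetronic acid), and a silyl ether cannot chelate in the later reduction.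

Step 15
Reactants: 18 methyl (4S,5R,6S)-6-(tert-butyldimethylsilyloxy)-5-[3-(tert-butyldiphenylsilyloxy)prop-1-en-2-yl]-6-{(2R,3R)-3-[3-(4-methoxybenzyloxy)prop-1-ynyl]-3-methyloxiran-2-yl}-4-(triethylsilyloxy)hex-2-ynoate
Product: 19 methyl (4S,5R,6S)-6-(tert-butyldimethylsilyloxy)-5-[3-(tert-butyldiphenylsilyloxy)prop-1-en-2-yl]-6-[(2R,3R)-3-(3-hydroxyprop-1-ynyl)-3-methyloxiran-2-yl]-4-(triethylsilyloxy)hex-2-ynoate
Conditions: DDQ, CH2Cl2/pH 7 buffer (10:1), 0 °C
Reagents that add atoms: none
Why: Oxidative cleavage of the 4-methoxybenzyl ether frees C1–OH; silyl ethers, epoxide and the electron-poor alkyne do not react with DDQ under buffered conditions.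

Step 16
Reactants: 19 methyl (4S,5R,6S)-6-(tert-butyldimethylsilyloxy)-5-[3-(tert-butyldiphenylsilyloxy)prop-1-en-2-yl]-6-[(2R,3R)-3-(3-hydroxyprop-1-ynyl)-3-methyloxiran-2-yl]-4-(triethylsilyloxy)hex-2-ynoate
Product: 21 methyl (4S,5S,6S)-6-(tert-butyldimethylsilyloxy)-5-[3-(tert-butyldiphenylsilyloxy)prop-1-en-2-yl]-6-[(2R,3R)-3-(3-hydroxyprop-1-ynyl)-3-methyloxiran-2-yl]-3-oxo-4-(triethylsilyloxy)hexanoate, via morpholino enoate 20 (not isolated)
Conditions: morpholine, Et2O, 0 °C → rt; then 10% aq. citric acid, THF, 0 °C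
Reagents that add atoms: water, O
Why: Conjugate addition of a secondary amine to the ynoate puts nitrogen on C9 (β to the ester); mild aqueous acid hydrolyses the vinylogous carbamate to the C9 ketone, a regiospecific hydration that leaves the unactivated C2≡C3 alkyne untouched.

Step 17
Reactants: 21 methyl (4S,5S,6S)-6-(tert-butyldimethylsilyloxy)-5-[3-(tert-butyldiphenylsilyloxy)prop-1-en-2-yl]-6-[(2R,3R)-3-(3-hydroxyprop-1-ynyl)-3-methyloxiran-2-yl]-3-oxo-4-(triethylsilyloxy)hexanoate
Product: 22 methyl (4S,5S,6S)-6-(tert-butyldimethylsilyloxy)-5-[3-(tert-butyldiphenylsilyloxy)prop-1-en-2-yl]-6-{(2R,3R)-3-[(1Z)-3-hydroxyprop-1-enyl]-3-methyloxiran-2-yl}-3-oxo-4-(triethylsilyloxy)hexanoate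
Conditions: H2 (1 atm), Lindlar catalyst (Pd on CaCO3, poisoned with Pb(OAc)2), quinoline, EtOAc, rt
Reagents that add atoms: none
Why: Lindlar semi-hydrogenation; syn addition of H2 gives the 2Z alkene, and the poisoned catalyst leaves the 1,1-disubstituted alkene, the epoxide and the keto ester alone.

Step 18
Reactants: 22 methyl (4S,5S,6S)-6-(tert-butyldimethylsilyloxy)-5-[3-(tert-butyldiphenylsilyloxy)prop-1-en-2-yl]-6-{(2R,3R)-3-[(1Z)-3-hydroxyprop-1-enyl]-3-methyloxiran-2-yl}-3-oxo-4-(triethylsilyloxy)hexanoate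
Product: 23 methyl (4S,5S,6S)-6-(tert-butyldimethylsilyloxy)-5-[3-(tert-butyldiphenylsilyloxy)prop-1-en-2-yl]-6-{(2R,3R)-3-methyl-3-[(1Z)-3-oxoprop-1-enyl]oxiran-2-yl}-3-oxo-4-(triethylsilyloxy)hexanoate
Conditions: MnO2, CH2Cl2, 0 °C → rt
Reagents that add atoms: none
Why: MnO2 oxidizes only the allylic alcohol, without acid or base, so the keto ester and the cis geometry are kept; 23 is filtered and used at once.

Step 19
Reactants: 23 methyl (4S,5S,6S)-6-(tert-butyldimethylsilyloxy)-5-[3-(tert-butyldiphenylsilyloxy)prop-1-en-2-yl]-6-{(2R,3R)-3-methyl-3-[(1Z)-3-oxoprop-1-enyl]oxiran-2-yl}-3-oxo-4-(triethylsilyloxy)hexanoate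
Product: 24 methyl (1(10)E,2Z,4R,5R,6S,7S,8S)-6-(tert-butyldimethylsilyloxy)-12-(tert-butyldiphenylsilyloxy)-4,5-epoxy-9-oxo-8-(triethylsilyloxy)germacra-1(10),2,11(13)-trien-14-oate
Conditions: piperidine (0.2 equiv), AcOH (0.4 equiv), 4 Å MS, CH2Cl2, slow addition of 23 to a final 1 mM, rt → 35 °C
Reagents that add atoms: none
Why: Proposed new method: piperidinium acetate turns the C1 aldehyde into its iminium ion and enolizes the β-keto ester at C10; the enol adds to C1 and the adduct loses piperidine (or water) by E1cB elimination to give the C10=C1 alkylidene, as in intermolecular Knoevenagel condensations of β-keto esters with enals, the closest known reaction type; closure of a ten-membered carbocycle this way has no close precedent. The ring closes in the 10-(enolendo)-exo-trig mode. No stereocenter is formed; the selectivities needed are the geometry at C10=C1 (C9 cis to C2, i.e. E) and retention of the 2Z alkene. The first follows from the ring, because a ten-membered ring that already holds the cis C2=C3 alkene takes the second diene alkene only as a ring-cis unit, and reversible amine addition–elimination lets the two geometries equilibrate. The second is protected by keeping the amine low and buffered as its acetate, and a trans-enal cannot reach C10 in any case. The trans-epoxide, the cis alkene and the sp2 C9 leave only three freely rotating ring bonds, which lowers the entropic cost, and high dilution with slow addition suppresses dimerization. Molecular sieves take up the water. Because the cis-dienone can close reversibly to a 2H-pyran, 24 is reduced without storage.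

Step 20
Reactants: 24 methyl (1(10)E,2Z,4R,5R,6S,7S,8S)-6-(tert-butyldimethylsilyloxy)-12-(tert-butyldiphenylsilyloxy)-4,5-epoxy-9-oxo-8-(triethylsilyloxy)germacra-1(10),2,11(13)-trien-14-oate
Product: 25 methyl (1(10)E,2Z,4R,5R,6S,7R,8S,9S)-6-(tert-butyldimethylsilyloxy)-12-(tert-butyldiphenylsilyloxy)-4,5-epoxy-9-hydroxy-8-(triethylsilyloxy)germacra-1(10),2,11(13)-trien-14-oate
Conditions: NaBH4, CeCl3·7H2O, MeOH/THF, −78 °C
Reagents that add atoms: none
Why: Luche reduction: the hard methoxyborohydride attacks the cerium-activated ketone in 1,2-fashion in preference to the doubly activated diene; hydride is expected anti to the C8–O bond (polar Felkin–Anh, no chelation by the silyl ether) and from the outer face of the ring, which gives the 8,9-threo (9S) alcohol.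

Step 21
Reactants: 25 methyl (1(10)E,2Z,4R,5R,6S,7R,8S,9S)-6-(tert-butyldimethylsilyloxy)-12-(tert-butyldiphenylsilyloxy)-4,5-epoxy-9-hydroxy-8-(triethylsilyloxy)germacra-1(10),2,11(13)-trien-14-oate
Product: 26 methyl (1(10)E,2Z,4R,5R,6S,7R,8S,9S)-9-acetoxy-6-(tert-butyldimethylsilyloxy)-12-(tert-butyldiphenylsilyloxy)-4,5-epoxy-8-(triethylsilyloxy)germacra-1(10),2,11(13)-trien-14-oate
Conditions: Ac2O, pyridine, DMAP (5 mol%), CH2Cl2, 0 °C
Reagents that add atoms: acetic anhydride, CC(=O)OC(C)=O
Why: Acetylation of the secondary allylic alcohol; O8 is silylated, so no acyl migration is possible at this stage.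

Step 22
Reactants: 26 methyl (1(10)E,2Z,4R,5R,6S,7R,8S,9S)-9-acetoxy-6-(tert-butyldimethylsilyloxy)-12-(tert-butyldiphenylsilyloxy)-4,5-epoxy-8-(triethylsilyloxy)germacra-1(10),2,11(13)-trien-14-oate
Product: 27 methyl (1(10)E,2Z,4R,5R,6S,7R,8S,9S)-9-acetoxy-6-(tert-butyldimethylsilyloxy)-12-(tert-butyldiphenylsilyloxy)-4,5-epoxy-8-hydroxygermacra-1(10),2,11(13)-trien-14-oate
Conditions: PPTS, MeOH/CH2Cl2, 0 °C
Reagents that add atoms: none
Why: Acid-catalysed methanolysis removes the triethylsilyl ether selectively; the hindered secondary TBS ether and the TBDPS ether solvolyse far more slowly, and the electron-poor dienyl epoxide resists ionization at 0 °C.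

Step 23
Reactants: 28 (Z)-2-methylbut-2-enoic acid (angelic acid)
Product: 29 (Z)-2-methylbut-2-en-1-ol
Conditions: LiAlH4, Et2O, 0 °C
Reagents that add atoms: none
Why: Hydride reduction of the acid to the allylic alcohol; the trisubstituted alkene keeps its Z geometry at 0 °C.

Step 24
Reactants: 29 (Z)-2-methylbut-2-en-1-ol
Product: 30 [(2R,3S)-2,3-dimethyloxiran-2-yl]methanol
Conditions: Ti(OiPr)4, D-(−)-diethyl tartrate, t-BuOOH, 4 Å MS, CH2Cl2, −20 °C
Reagents that add atoms: tert-butyl hydroperoxide, CC(C)(C)OO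
Why: Sharpless asymmetric epoxidation; D-(−)-tartrate delivers oxygen to the face that gives the (2R,3S)-epoxy alcohol, which sets both stereocenters of the acyl group.

Step 25
Reactants: 30 [(2R,3S)-2,3-dimethyloxiran-2-yl]methanol
Product: 31 (2S,3S)-2,3-dimethyloxirane-2-carboxylic acid
Conditions: TEMPO (20 mol%), PhI(OAc)2, MeCN/H2O (1:1), rt
Reagents that add atoms: water, O
Why: Oxoammonium oxidation of the primary alcohol through the aldehyde hydrate to the acid; the spatial arrangement is unchanged (the C2 descriptor changes only because the priorities change) and the quaternary α-carbon cannot epimerize.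

Step 26
Reactants: 31 (2S,3S)-2,3-dimethyloxirane-2-carboxylic acid; 27 methyl (1(10)E,2Z,4R,5R,6S,7R,8S,9S)-9-acetoxy-6-(tert-butyldimethylsilyloxy)-12-(tert-butyldiphenylsilyloxy)-4,5-epoxy-8-hydroxygermacra-1(10),2,11(13)-trien-14-oate
Product: 33 methyl (1(10)E,2Z,4R,5R,6S,7R,8S,9S)-9-acetoxy-6-(tert-butyldimethylsilyloxy)-12-(tert-butyldiphenylsilyloxy)-8-{[(2S,3S)-2,3-dimethyloxiran-2-yl]carbonyloxy}-4,5-epoxygermacra-1(10),2,11(13)-trien-14-oate, via mixed anhydride 32 (not isolated)
Conditions: 31, 2,4,6-trichlorobenzoyl chloride, Et3N, toluene, rt; then 27, DMAP, toluene, 0 °C → rt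
Reagents that add atoms: none
Why: Yamaguchi esterification: DMAP attacks the mixed anhydride at the unhindered epoxy-acyl carbonyl and the acylpyridinium acylates the hindered C8 hydroxyl; low temperature and an excess of activated acid favour esterification over O9→O8 acetyl migration, and no exo-methylene lactone is yet present to take up DMAP.

Step 27
Reactants: 33 methyl (1(10)E,2Z,4R,5R,6S,7R,8S,9S)-9-acetoxy-6-(tert-butyldimethylsilyloxy)-12-(tert-butyldiphenylsilyloxy)-8-{[(2S,3S)-2,3-dimethyloxiran-2-yl]carbonyloxy}-4,5-epoxygermacra-1(10),2,11(13)-trien-14-oate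
Product: 34 methyl (1(10)E,2Z,4R,5R,6S,7S,8S,9S)-9-acetoxy-8-{[(2S,3S)-2,3-dimethyloxiran-2-yl]carbonyloxy}-4,5-epoxy-6,12-dihydroxygermacra-1(10),2,11(13)-trien-14-oate
Conditions: Bu4NF, AcOH (1:1), THF, 0 °C → rt
Reagents that add atoms: none
Why: Fluoride cleaves both silyl ethers; buffering with acetic acid keeps the medium near neutral so that the allylic acetate, the epoxy ester and the vinyl epoxide survive.

Step 28
Reactants: 34 methyl (1(10)E,2Z,4R,5R,6S,7S,8S,9S)-9-acetoxy-8-{[(2S,3S)-2,3-dimethyloxiran-2-yl]carbonyloxy}-4,5-epoxy-6,12-dihydroxygermacra-1(10),2,11(13)-trien-14-oate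
Product: 37 CNP0229507.6: methyl (1(10)E,2Z,4R,5R,6S,7R,8S,9S)-9-acetoxy-8-{[(2S,3S)-2,3-dimethyloxiran-2-yl]carbonyloxy}-4,5-epoxygermacra-1(10),2,11(13)-trien-12,6-olid-14-oate, via hydroxy enal 35 (not isolated), via lactol 36 (not isolated)
Conditions: TEMPO (20 mol%), PhI(OAc)2, CH2Cl2, rt
Reagents that add atoms: none
Why: TEMPO/PhI(OAc)2 oxidative lactonization of a 2-methylene-1,4-diol: the oxoammonium salt oxidizes the primary allylic alcohol to the enal, the C6 hydroxyl closes to the five-membered lactol (5-exo-trig) and a second oxidation gives the lactone; C6 and C7 are already trans, so the trans-fused α-methylene lactone results, and the secondary alcohol is not oxidized at a competitive rate.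

## Compound list

1 | (E)-3-methylpent-2-en-4-yn-1-ol | C#C/C(C)=C/CO | starting material
2 | [(2R,3R)-3-ethynyl-3-methyloxiran-2-yl]methanol | OC[C@H]1O[C@]1(C)C#C | intermediate
3 | triethyl{[(2R,3R)-3-ethynyl-3-methyloxiran-2-yl]methoxy}silane | CC[Si](CC)(CC)OC[C@H]1O[C@]1(C)C#C | intermediate
4 | 3-[(2R,3R)-2-methyl-3-(triethylsilyloxymethyl)oxiran-2-yl]prop-2-yn-1-ol | CC[Si](CC)(CC)OC[C@H]1O[C@]1(C)C#CCO | intermediate
5 | triethyl({(2R,3R)-3-[3-(4-methoxybenzyloxy)prop-1-ynyl]-3-methyloxiran-2-yl}methoxy)silane | CC[Si](CC)(CC)OC[C@H]1O[C@]1(C)C#CCOCc1ccc(OC)cc1 | intermediate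
6 | (2S,3R)-3-[3-(4-methoxybenzyloxy)prop-1-ynyl]-3-methyloxirane-2-carbaldehyde | O=C[C@H]1O[C@]1(C)C#CCOCc1ccc(OC)cc1 | intermediate
7 | (4S)-4-benzyl-1,3-oxazolidin-2-one | O=C1N[C@@H](Cc2ccccc2)CO1 | starting material
8 | 3-methylbut-2-enoyl chloride | CC(C)=CC(=O)Cl | starting material
9 | (4S)-4-benzyl-3-(3-methylbut-2-enoyl)-1,3-oxazolidin-2-one | CC(C)=CC(=O)N1[C@@H](Cc2ccccc2)COC1=O | intermediate
10 | (4S)-4-benzyl-3-[(2S,3S)-3-hydroxy-3-{(2R,3R)-3-[3-(4-methoxybenzyloxy)prop-1-ynyl]-3-methyloxiran-2-yl}-2-(prop-1-en-2-yl)propanoyl]-1,3-oxazolidin-2-one | O=C1OC[C@H](Cc2ccccc2)N1C(=O)[C@@H](C(C)=C)[C@H](O)[C@H]1O[C@]1(C)C#CCOCc1ccc(OC)cc1 | intermediate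
11 | C6 TBS ether of 10, (2S,3S) | O=C1OC[C@H](Cc2ccccc2)N1C(=O)[C@@H](C(C)=C)[C@H](O[Si](C)(C)C(C)(C)C)[C@H]1O[C@]1(C)C#CCOCc1ccc(OC)cc1 | intermediate
12 | C12 allylic alcohol, 2-(3-hydroxyprop-1-en-2-yl) analogue of 11, (2S,3S) | O=C1OC[C@H](Cc2ccccc2)N1C(=O)[C@@H](C(=C)CO)[C@H](O[Si](C)(C)C(C)(C)C)[C@H]1O[C@]1(C)C#CCOCc1ccc(OC)cc1 | intermediate
13 | C12 TBDPS ether of 12, (2S,3S) | O=C1OC[C@H](Cc2ccccc2)N1C(=O)[C@@H](C(=C)CO[Si](c2ccccc2)(c2ccccc2)C(C)(C)C)[C@H](O[Si](C)(C)C(C)(C)C)[C@H]1O[C@]1(C)C#CCOCc1ccc(OC)cc1 | intermediate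
14 | (2R,3S)-3-(tert-butyldimethylsilyloxy)-2-[3-(tert-butyldiphenylsilyloxy)prop-1-en-2-yl]-3-{(2R,3R)-3-[3-(4-methoxybenzyloxy)prop-1-ynyl]-3-methyloxiran-2-yl}propan-1-ol | OC[C@@H](C(=C)CO[Si](c1ccccc1)(c1ccccc1)C(C)(C)C)[C@H](O[Si](C)(C)C(C)(C)C)[C@H]1O[C@]1(C)C#CCOCc1ccc(OC)cc1 | intermediate
15 | (2S,3S)-3-(tert-butyldimethylsilyloxy)-2-[3-(tert-butyldiphenylsilyloxy)prop-1-en-2-yl]-3-{(2R,3R)-3-[3-(4-methoxybenzyloxy)prop-1-ynyl]-3-methyloxiran-2-yl}propanal | O=C[C@@H](C(=C)CO[Si](c1ccccc1)(c1ccccc1)C(C)(C)C)[C@H](O[Si](C)(C)C(C)(C)C)[C@H]1O[C@]1(C)C#CCOCc1ccc(OC)cc1 | intermediate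
16 | methyl prop-2-ynoate | C#CC(=O)OC | starting material
17 | methyl (4S,5R,6S)-6-(tert-butyldimethylsilyloxy)-5-[3-(tert-butyldiphenylsilyloxy)prop-1-en-2-yl]-4-hydroxy-6-{(2R,3R)-3-[3-(4-methoxybenzyloxy)prop-1-ynyl]-3-methyloxiran-2-yl}hex-2-ynoate | COC(=O)C#C[C@@H](O)[C@@H](C(=C)CO[Si](c1ccccc1)(c1ccccc1)C(C)(C)C)[C@H](O[Si](C)(C)C(C)(C)C)[C@H]1O[C@]1(C)C#CCOCc1ccc(OC)cc1 | intermediate
18 | C8 triethylsilyl ether of 17, (4S,5R,6S) | COC(=O)C#C[C@@H](O[Si](CC)(CC)CC)[C@@H](C(=C)CO[Si](c1ccccc1)(c1ccccc1)C(C)(C)C)[C@H](O[Si](C)(C)C(C)(C)C)[C@H]1O[C@]1(C)C#CCOCc1ccc(OC)cc1 | intermediate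
19 | methyl (4S,5R,6S)-6-(tert-butyldimethylsilyloxy)-5-[3-(tert-butyldiphenylsilyloxy)prop-1-en-2-yl]-6-[(2R,3R)-3-(3-hydroxyprop-1-ynyl)-3-methyloxiran-2-yl]-4-(triethylsilyloxy)hex-2-ynoate | COC(=O)C#C[C@@H](O[Si](CC)(CC)CC)[C@@H](C(=C)CO[Si](c1ccccc1)(c1ccccc1)C(C)(C)C)[C@H](O[Si](C)(C)C(C)(C)C)[C@H]1O[C@]1(C)C#CCO | intermediate
20 | methyl (2E,4S,5R,6S)-3-(morpholin-4-yl)hex-2-enoate analogue of 19 (morpholino enoate) | COC(=O)/C=C(/N1CCOCC1)[C@@H](O[Si](CC)(CC)CC)[C@@H](C(=C)CO[Si](c1ccccc1)(c1ccccc1)C(C)(C)C)[C@H](O[Si](C)(C)C(C)(C)C)[C@H]1O[C@]1(C)C#CCO | intermediate (not isolated)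
21 | methyl (4S,5S,6S)-6-(tert-butyldimethylsilyloxy)-5-[3-(tert-butyldiphenylsilyloxy)prop-1-en-2-yl]-6-[(2R,3R)-3-(3-hydroxyprop-1-ynyl)-3-methyloxiran-2-yl]-3-oxo-4-(triethylsilyloxy)hexanoate | COC(=O)CC(=O)[C@@H](O[Si](CC)(CC)CC)[C@@H](C(=C)CO[Si](c1ccccc1)(c1ccccc1)C(C)(C)C)[C@H](O[Si](C)(C)C(C)(C)C)[C@H]1O[C@]1(C)C#CCO | intermediate
22 | methyl (4S,5S,6S)-…-6-{(2R,3R)-3-[(1Z)-3-hydroxyprop-1-enyl]-3-methyloxiran-2-yl}-3-oxo-4-(triethylsilyloxy)hexanoate (Z-allylic alcohol) | COC(=O)CC(=O)[C@@H](O[Si](CC)(CC)CC)[C@@H](C(=C)CO[Si](c1ccccc1)(c1ccccc1)C(C)(C)C)[C@H](O[Si](C)(C)C(C)(C)C)[C@H]1O[C@]1(C)/C=C\CO | intermediate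
23 | methyl (4S,5S,6S)-…-6-{(2R,3R)-3-methyl-3-[(1Z)-3-oxoprop-1-enyl]oxiran-2-yl}-3-oxo-4-(triethylsilyloxy)hexanoate (cis-enal keto ester) | COC(=O)CC(=O)[C@@H](O[Si](CC)(CC)CC)[C@@H](C(=C)CO[Si](c1ccccc1)(c1ccccc1)C(C)(C)C)[C@H](O[Si](C)(C)C(C)(C)C)[C@H]1O[C@]1(C)/C=C\C=O | intermediate
24 | methyl (1(10)E,2Z,4R,5R,6S,7S,8S)-6-(tert-butyldimethylsilyloxy)-12-(tert-butyldiphenylsilyloxy)-4,5-epoxy-9-oxo-8-(triethylsilyloxy)germacra-1(10),2,11(13)-trien-14-oate | O=C1[C@@H](O[Si](CC)(CC)CC)[C@@H](C(=C)CO[Si](c2ccccc2)(c2ccccc2)C(C)(C)C)[C@H](O[Si](C)(C)C(C)(C)C)[C@H]2O[C@]2(C)/C=C\C=C/1C(=O)OC | intermediate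
25 | (9S)-9-hydroxy analogue of 24, (4R,5R,6S,7R,8S,9S) | O[C@@H]1[C@@H](O[Si](CC)(CC)CC)[C@@H](C(=C)CO[Si](c2ccccc2)(c2ccccc2)C(C)(C)C)[C@H](O[Si](C)(C)C(C)(C)C)[C@H]2O[C@]2(C)/C=C\C=C/1C(=O)OC | intermediate
26 | 9-acetate of 25 | CC(=O)O[C@@H]1[C@@H](O[Si](CC)(CC)CC)[C@@H](C(=C)CO[Si](c2ccccc2)(c2ccccc2)C(C)(C)C)[C@H](O[Si](C)(C)C(C)(C)C)[C@H]2O[C@]2(C)/C=C\C=C/1C(=O)OC | intermediate
27 | 9-acetoxy-8-hydroxy compound (26 without the triethylsilyl group) | CC(=O)O[C@@H]1[C@@H](O)[C@@H](C(=C)CO[Si](c2ccccc2)(c2ccccc2)C(C)(C)C)[C@H](O[Si](C)(C)C(C)(C)C)[C@H]2O[C@]2(C)/C=C\C=C/1C(=O)OC | intermediate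
28 | (Z)-2-methylbut-2-enoic acid | C/C=C(/C)C(=O)O | starting material
29 | (Z)-2-methylbut-2-en-1-ol | C/C=C(/C)CO | intermediate
30 | [(2R,3S)-2,3-dimethyloxiran-2-yl]methanol | OC[C@@]1(C)O[C@H]1C | intermediate
31 | (2S,3S)-2,3-dimethyloxirane-2-carboxylic acid | OC(=O)[C@@]1(C)O[C@H]1C | intermediate
32 | (2S,3S)-2,3-dimethyloxirane-2-carboxylic 2,4,6-trichlorobenzoic anhydride | O=C(OC(=O)c1c(Cl)cc(Cl)cc1Cl)[C@@]1(C)O[C@H]1C | intermediate (not isolated)
33 | 8-O-[(2S,3S)-2,3-dimethyloxirane-2-carbonyl] derivative of 27 | CC(=O)O[C@@H]1[C@@H](OC(=O)[C@@]2(C)O[C@H]2C)[C@@H](C(=C)CO[Si](c2ccccc2)(c2ccccc2)C(C)(C)C)[C@H](O[Si](C)(C)C(C)(C)C)[C@H]2O[C@]2(C)/C=C\C=C/1C(=O)OC | intermediate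
34 | 6,12-diol, (4R,5R,6S,7S,8S,9S) | CC(=O)O[C@@H]1[C@@H](OC(=O)[C@@]2(C)O[C@H]2C)[C@@H](C(=C)CO)[C@H](O)[C@H]2O[C@]2(C)/C=C\C=C/1C(=O)OC | intermediate
35 | 6-hydroxy-12-al (hydroxy enal) | CC(=O)O[C@@H]1[C@@H](OC(=O)[C@@]2(C)O[C@H]2C)[C@@H](C(=C)C=O)[C@H](O)[C@H]2O[C@]2(C)/C=C\C=C/1C(=O)OC | intermediate (not isolated)
36 | 12-hydroxy-6,12-epoxy lactol (both C12 epimers) | C=C1C(O)O[C@H]2[C@H]1[C@H](OC(=O)[C@@]1(C)O[C@H]1C)[C@@H](OC(C)=O)/C(C(=O)OC)=C\C=C/[C@@]1(C)O[C@H]21 | intermediate (not isolated)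
37 | CNP0229507.6, (4R,5R,6S,7R,8S,9S)-12,6-olide | C=C1C(=O)O[C@H]2[C@H]1[C@H](OC(=O)[C@@]1(C)O[C@H]1C)[C@@H](OC(C)=O)/C(C(=O)OC)=C\C=C/[C@@]1(C)O[C@H]21 | target

## Step count and least certain steps

Total: 28 steps. Longest linear sequence: 24 steps (1 → 37 through steps 1–5, 7–22 and 26–28).

Step 19 (key step, proposed new method).
- What may go wrong: reversible conjugate addition of piperidine to the cis-enal isomerizes it to the trans-enal faster than the ring closes, and the trans isomer can only oligomerize. The medium-ring closure is slow enough for intermolecular condensation to compete even at high dilution. The product cis-dienone may be drained into its 2H-pyran valence isomer. Long exposure to amine may epimerize C8, which is α to the ketone.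
- Fallback (known chemistry), from 22 back to 24: Corey–Kim chlorination (NCS, Me2S, CH2Cl2, −20 °C) converts the Z-allylic alcohol into the (Z)-allylic chloride F1 without touching the alkene geometry. Cs2CO3 with catalytic CsI in MeCN under high dilution then alkylates C10 with C1, in the manner of the established macrocyclizations of malonates and β-keto esters with allylic chlorides, and gives the ten-membered β-keto ester F2 (10-exo-tet, irreversible, no amine, no enal). Selenenylation at C10 (NaH, PhSeCl, THF, −78 °C) gives selenide F3, and oxidation with H2O2 followed by syn elimination toward C1 rejoins the route at 24.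

Step 20 (Luche reduction).
- What may go wrong: hydride delivery from the wrong face, because the ring conformation and not the C8 substituent may decide, and competing conjugate addition to the doubly activated diene.
- Fallback: the 9-epimer F4 is not discarded. Mitsunobu esterification with acetic acid (PPh3, DIAD, toluene, 0 °C) inverts C9 and installs the acetate in one operation, rejoining the route at 26.

Step 26 (esterification of O8).
- What may go wrong: the hindered hydroxyl acylates slowly, so base-induced migration of the acetyl group from O9 to O8 can come first and lead to the transposed diester; DMAP may also attack the allylic acetate in SN2′ fashion.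
- Fallback, from 24 to 33: the order of the end game is changed. PPTS in MeOH removes the triethylsilyl group of 24 to give hydroxy ketone F5. Yamaguchi esterification with 31 (through 32) gives acyloxy ketone F6, where no neighbouring ester exists to migrate. Luche reduction gives alcohol F7 (the acyloxy group cannot chelate and reinforces the polar Felkin–Anh preference), and acetylation of F7 rejoins the route at 33.

Step 13 (alkynylation).
- What may go wrong: loss of facial control at C8, because the substrate bias (α-branch and β-silyloxy group) opposes the catalyst, and epimerization or alkene migration in the α-vinyl aldehyde during a slow zinc-mediated addition.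
- Fallback, from 15 to 17: the lithium acetylide of 16 (LiHMDS, THF, −78 °C) adds within minutes and gives 17 together with its C8 epimer F8. Dess–Martin oxidation of the mixture gives ynone F9. (S)-2-Methyl-CBS-oxazaborolidine with catecholborane at −78 °C reduces F9 under catalyst control (alkynyl as the small group) and returns 17.

Step 9 (allylic oxidation).
- What may go wrong: over-oxidation to the enal, stalling at partial conversion, or attack at the propargylic ether carbon instead of the isopropenyl methyl group.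
- Fallback, from 11 to 12: ene-type chlorination of the isopropenyl group with HOCl (NaOCl, CeCl3·7H2O, CH2Cl2/H2O, 0 °C) gives allylic chloride F10. Displacement with sodium formate (Bu4NI, DMF) gives formate F11, and methanolysis (NaHCO3, MeOH, 0 °C) rejoins the route at 12.

## Further compounds

F1 | step 19 | (Z)-allylic chloride from 22 (C1–Cl in place of C1–OH) | COC(=O)CC(=O)[C@@H](O[Si](CC)(CC)CC)[C@@H](C(=C)CO[Si](c1ccccc1)(c1ccccc1)C(C)(C)C)[C@H](O[Si](C)(C)C(C)(C)C)[C@H]1O[C@]1(C)/C=C\CCl
F2 | step 19 | ten-membered β-keto ester with C1 as CH2 and C10 as CH (C10 epimers, 2Z) | O=C1[C@@H](O[Si](CC)(CC)CC)[C@@H](C(=C)CO[Si](c2ccccc2)(c2ccccc2)C(C)(C)C)[C@H](O[Si](C)(C)C(C)(C)C)[C@H]2O[C@]2(C)/C=C\CC1C(=O)OC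
F3 | step 19 | 10-phenylselanyl derivative of F2 | O=C1[C@@H](O[Si](CC)(CC)CC)[C@@H](C(=C)CO[Si](c2ccccc2)(c2ccccc2)C(C)(C)C)[C@H](O[Si](C)(C)C(C)(C)C)[C@H]2O[C@]2(C)/C=C\CC1([Se]c1ccccc1)C(=O)OC
F4 | step 20 | 9-epimer of 25 ((9R)-alcohol) | O[C@H]1[C@@H](O[Si](CC)(CC)CC)[C@@H](C(=C)CO[Si](c2ccccc2)(c2ccccc2)C(C)(C)C)[C@H](O[Si](C)(C)C(C)(C)C)[C@H]2O[C@]2(C)/C=C\C=C/1C(=O)OC
F5 | step 26 | 8-hydroxy-9-oxo macrocycle (24 without the triethylsilyl group) | O=C1[C@@H](O)[C@@H](C(=C)CO[Si](c2ccccc2)(c2ccccc2)C(C)(C)C)[C@H](O[Si](C)(C)C(C)(C)C)[C@H]2O[C@]2(C)/C=C\C=C/1C(=O)OC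
F6 | step 26 | 8-O-[(2S,3S)-2,3-dimethyloxirane-2-carbonyl]-9-oxo macrocycle | O=C1[C@@H](OC(=O)[C@@]2(C)O[C@H]2C)[C@@H](C(=C)CO[Si](c2ccccc2)(c2ccccc2)C(C)(C)C)[C@H](O[Si](C)(C)C(C)(C)C)[C@H]2O[C@]2(C)/C=C\C=C/1C(=O)OC
F7 | step 26 | (9S)-9-hydroxy derivative of F6 | O[C@@H]1[C@@H](OC(=O)[C@@]2(C)O[C@H]2C)[C@@H](C(=C)CO[Si](c2ccccc2)(c2ccccc2)C(C)(C)C)[C@H](O[Si](C)(C)C(C)(C)C)[C@H]2O[C@]2(C)/C=C\C=C/1C(=O)OC
F8 | step 13 | C8 epimer of 17 ((4R)-carbinol) | COC(=O)C#C[C@H](O)[C@@H](C(=C)CO[Si](c1ccccc1)(c1ccccc1)C(C)(C)C)[C@H](O[Si](C)(C)C(C)(C)C)[C@H]1O[C@]1(C)C#CCOCc1ccc(OC)cc1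
F9 | step 13 | 4-oxo-hex-2-ynoate (ynone) from 17 and F8 | COC(=O)C#CC(=O)[C@@H](C(=C)CO[Si](c1ccccc1)(c1ccccc1)C(C)(C)C)[C@H](O[Si](C)(C)C(C)(C)C)[C@H]1O[C@]1(C)C#CCOCc1ccc(OC)cc1
F10 | step 9 | 2-(3-chloroprop-1-en-2-yl) analogue of 11 (allylic chloride) | O=C1OC[C@H](Cc2ccccc2)N1C(=O)[C@@H](C(=C)CCl)[C@H](O[Si](C)(C)C(C)(C)C)[C@H]1O[C@]1(C)C#CCOCc1ccc(OC)cc1
F11 | step 9 | formate ester of 12 | O=C1OC[C@H](Cc2ccccc2)N1C(=O)[C@@H](C(=C)COC=O)[C@H](O[Si](C)(C)C(C)(C)C)[C@H]1O[C@]1(C)C#CCOCc1ccc(OC)cc1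
A1 | alternative 1 | 4,5-deoxy target (4E alkene in place of the epoxide), trienoate lactone | C=C1C(=O)O[C@H]2[C@H]1[C@H](OC(=O)[C@@]1(C)O[C@H]1C)[C@@H](OC(C)=O)/C(C(=O)OC)=C\C=C/C(C)=C/2
A2 | alternative 1 | 6-deoxy seco acid: 9-acetoxy-8-[(2S,3S)-2,3-dimethyloxirane-2-carbonyloxy]-14-methoxy-14-oxogermacra-1(10)E,2Z,4E,11(13)-tetraen-12-oic acid | C=C(C(=O)O)[C@@H]1[C@H](OC(=O)[C@@]2(C)O[C@H]2C)[C@@H](OC(C)=O)/C(C(=O)OC)=C\C=C/C(C)=C/C1
A3 | alternative 2 | exo (6+4) adduct, ketone bridge joining C4 and C9 | O=C1[C@]2(C)C=CC=C(C(=O)OC)[C@H]1[C@H](O[Si](C)(C)C(C)(C)C)C(CC(=O)OC)=C[C@@H]2O[Si](C)(C)C(C)(C)C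
A4 | alternative 2 | methyl 4-methyl-3-oxocyclohepta-1,4,6-triene-1-carboxylate (tropone) | O=C1C=C(C(=O)OC)C=CC=C1C
A5 | alternative 2 | methyl (3E)-4-(tert-butyldimethylsilyloxy)-3-[(E)-(tert-butyldimethylsilyloxy)methylidene]but-3-enoate (1,4-bis(silyloxy)diene) | COC(=O)CC(/C=C/O[Si](C)(C)C(C)(C)C)=C\O[Si](C)(C)C(C)(C)C
A6 | alternative 3 | ten-membered 1(10),2,4-triene lactone with 8-O-triethylsilyl group | C=C1C(=O)O[C@H]2[C@H]1[C@H](O[Si](CC)(CC)CC)[C@@H](OC(C)=O)/C(C(=O)OC)=C\C=C/C(C)=C/2
A7 | alternative 3 | cis-fused hexalin (C5–C10 bond closed; one cis-fused diastereomer drawn) | C=C1C(=O)O[C@H]2[C@H]1[C@H](O[Si](CC)(CC)CC)[C@@H](OC(C)=O)[C@]3(C(=O)OC)C=CC=C(C)[C@H]23
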